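The constants of the recipe give the first number: for G to become X as fast as it enters, each D in the flask must turn over

  required frequency = charge of G / (dosing time × c_D) = 1250 /h

The decision for the next run is whether 10 µM of D delivers this or more D must be charged.

in all of them: G 0.10 M (fed, over 8.0 h)
- maple: D 5 µM; run made earlier
- flask: D 10 µM; time 8.0 h
- maple (time / h: X / %, G / %): 0.200: 0, 3; 0.417: 1, 5; 1.00: 4, 11; 2.50: 12, 20

(standard deviation of a reading: 1.5 percentage points)
- X present at 8.0 h, in percent of the G charged
- G present at 8.0 h, in percent of the G charged
- percentages count the whole charge, also what has not yet gone in
- a reading or a percentage of X counts all its forms, free or not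
- no earlier run changes the charge of D; that part of a forecast is a guess

In the maple run, X formed at 1030 /h per D between 0.417 h and 1.00 h, then at 1070 /h between 1.00 h and 2.50 h, while G climbed from 5% to 20%. Within the scatter, X formation therefore reads as zero order in G over that range, and the later figure is taken as the capacity (a turnover frequency), the X made per hour per D. It is a reading, with 1.5 percentage points of scatter on each point.

Assuming that X formation scales with D, which is a guess, the flask falls short of the feed, since capacity is less than required, and G accumulates:

  X at the end = capacity × c_D × time / charge of G = 85.3%

That leaves 14.7% as G.

The forecast gives 83% of X (66% to 89%) and 17% of G (11% to 34%), with G approaching “a quasi-steady level where consumption equals feed”, whereas the reckoning above has G accumulating throughout the feed.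

The flask gives 67.8% of X and 32.2% of G.

    D + X ⇌ L (K = 53.0 /M, k = 5.00 × 10⁻⁴ /M/s)
    G + D → X + D, rate k2*[G]*[D]/(1 + ([G]/Km2)) (3.70 mM, k = 96.0 /M/s)

In the flask, free D stands at 90.0% of its charge at 4.00 h and 64.7% at 8.00 h, the rest being L. Capacity applied to the mean of those two readings gives 33.0% of X over that interval, and the flask gained 34 points. The neighbour flask, charged with 4.00 µM of D, requires 3120 /h. Its free D ends at 81.6%, so capacity on the mean of charge and end gives 31.0% of X. That flask reads 32.3% of X and 67.7% of G.

The earlier runs and the new flask are calculated with constants of no real substance, and the scatter is random.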